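**Plan**

- Cuts, in retrosynthetic order: (1) the N1–SO2Ph bond of a protected precursor; (2) the C2'=C3' double bond of the N-linked indole (primed locants); (3) the C3–N1' bond between the two halves; (4) the aryl–prenyl bonds at C6 and C6'.
- Enabling feature: C2' and C3' are both plain CH, and N1' is fully substituted by C7a' and by C3 of the N–H indole. C2' can therefore start as a formyl carbon on N1' and C3' as a benzylic ylide carbon on C3a'.
- Forward, part 1: the N–H indole ring is bought as 6-bromoindole. Two Stille prenylations are followed by a Buchwald–Hartwig amination that joins a 3-iodoindole to a 2-(silyloxymethyl)aniline.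
- Forward, part 2: N-formylation and conversion of the benzylic oxygen into a phosphonium salt set up the intramolecular Wittig reaction. It closes the pyrrole ring of the second indole, the only ring made in the route, and desulfonylation ends the sequence.
- Stereochemistry: there is none to set. The target has no stereocentre, and each alkene carries two methyl groups on one carbon, so no E/Z isomers exist.

Key step: step 10

Remark: prenyl = 3-methylbut-2-en-1-yl and TBS = tert-butyldimethylsilyl. The four starting materials are taken to be catalogue chemicals.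

**Step 1**
Reactants: 1 6-bromoindole; 2 tributyl(3-methylbut-2-en-1-yl)stannane
Product: 3 6-prenylindole
Conditions: Pd(PPh3)4 (5 mol %), DMF, 100 °C
Reagents that add atoms: none
Why: Migita–Kosugi–Stille coupling: oxidative addition of the C6–Br bond to zerovalent palladium, prenyl transfer from tin and reductive elimination at the unhindered CH2 terminus should give the linear prenyl arene under neutral conditions that leave the free N–H alone.

**Step 2**
Reactants: 3 6-prenylindole
Product: 5 3-iodo-1-(phenylsulfonyl)-6-prenylindole, via 3-iodo-6-prenylindole 4 (not isolated)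
Conditions: I2 (1.0 equiv), KOH (powder, 4 equiv), DMF, 0 °C → rt; then PhSO2Cl, 0 °C → rt, same flask
Reagents that add atoms: iodine, II; benzenesulfonyl chloride, O=S(=O)(Cl)c1ccccc1
Why: Electrophilic aromatic iodination followed by N-sulfonylation: iodine should attack the indolyl anion at C3 far faster than it attacks the trisubstituted alkene, and capping N1 in the same flask turns the fragile 3-iodoindole into a stable coupling partner.

**Step 3**
Reactants: 6 (2-amino-4-bromophenyl)methanol
Product: 7 5-bromo-2-[(tert-butyldimethylsilyloxy)methyl]aniline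
Conditions: TBSCl, imidazole, CH2Cl2, 0 °C → rt
Reagents that add atoms: tert-butyldimethylsilyl chloride, CC(C)(C)[Si](C)(C)Cl
Why: Standard silyl ether formation, selective for the primary alcohol because any N–Si bond at the aniline is labile and should not survive aqueous work-up.

**Step 4**
Reactants: 7 5-bromo-2-[(tert-butyldimethylsilyloxy)methyl]aniline; 2 tributyl(3-methylbut-2-en-1-yl)stannane
Product: 8 2-[(tert-butyldimethylsilyloxy)methyl]-5-prenylaniline
Conditions: Pd(PPh3)4 (5 mol %), DMF, 100 °C
Reagents that add atoms: none
Why: Second Migita–Kosugi–Stille prenylation with the same regiochemical logic as step 1; the free aniline and the silyl ether are inert under the neutral conditions.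

**Step 5**
Reactants: 5 3-iodo-1-(phenylsulfonyl)-6-prenylindole; 8 2-[(tert-butyldimethylsilyloxy)methyl]-5-prenylaniline
Product: 9 N-{2-[(tert-butyldimethylsilyloxy)methyl]-5-prenylphenyl}-1-(phenylsulfonyl)-6-prenylindol-3-amine
Conditions: Pd2(dba)3 (2.5 mol %), XPhos (10 mol %), Cs2CO3, toluene, 100 °C
Reagents that add atoms: none
Why: Buchwald–Hartwig amination: the C3–I bond of the N-sulfonylindole adds readily to zerovalent palladium, the bulky biaryl phosphine promotes C–N reductive elimination with the ortho-substituted aniline, and the weak carbonate base in toluene spares the sulfonyl and silyl groups.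

**Step 6**
Reactants: 9 N-{2-[(tert-butyldimethylsilyloxy)methyl]-5-prenylphenyl}-1-(phenylsulfonyl)-6-prenylindol-3-amine
Product: 10 N-{2-[(tert-butyldimethylsilyloxy)methyl]-5-prenylphenyl}-N-[1-(phenylsulfonyl)-6-prenylindol-3-yl]formamide
Conditions: HCO2H, Ac2O, 55 °C (forms AcOCHO); then 9, THF, 0 → 45 °C
Reagents that add atoms: acetic formic anhydride, CC(=O)OC=O (formyl group; generated from formic acid, O=CO, and acetic anhydride, CC(=O)OC(C)=O)
Why: N-Formylation with a mixed anhydride: acetic formic anhydride hands over its more electrophilic and less hindered formyl group even to weakly nucleophilic diarylamines, and the anhydrous, weakly acidic medium should leave the TBS ether and the prenyl groups intact.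

**Step 7**
Reactants: 10 N-{2-[(tert-butyldimethylsilyloxy)methyl]-5-prenylphenyl}-N-[1-(phenylsulfonyl)-6-prenylindol-3-yl]formamide
Product: 11 N-[2-(hydroxymethyl)-5-prenylphenyl]-N-[1-(phenylsulfonyl)-6-prenylindol-3-yl]formamide
Conditions: Bu4NF, AcOH (1 equiv each), THF, 0 °C → rt
Reagents that add atoms: none
Why: Fluoride-mediated desilylation; the acetic acid buffer protonates the alkoxide as it forms, so it should not attack the neighbouring formamide or the sulfonyl group.

**Step 8**
Reactants: 11 N-[2-(hydroxymethyl)-5-prenylphenyl]-N-[1-(phenylsulfonyl)-6-prenylindol-3-yl]formamide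
Product: 13 N-[2-(bromomethyl)-5-prenylphenyl]-N-[1-(phenylsulfonyl)-6-prenylindol-3-yl]formamide, via benzylic mesylate 12 (not isolated)
Conditions: MsCl, Et3N, CH2Cl2, −20 °C; then LiBr, THF, 0 °C → rt
Reagents that add atoms: methanesulfonyl chloride, CS(=O)(=O)Cl (atoms kept only in 12); lithium bromide, [Li+].[Br-]
Why: Mesylation followed by Finkelstein-type SN2 displacement with bromide, the acid-free protocol used for prenyl-type substrates, avoids both HBr that could add to the trisubstituted alkenes and phosphine/tetrahalomethane reagents that can attack formamides.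

**Step 9**
Reactants: 13 N-[2-(bromomethyl)-5-prenylphenyl]-N-[1-(phenylsulfonyl)-6-prenylindol-3-yl]formamide; 14 triphenylphosphine
Product: 15 {2-[formyl(1-(phenylsulfonyl)-6-prenylindol-3-yl)amino]-4-prenylbenzyl}triphenylphosphonium bromide
Conditions: toluene, 80 °C
Reagents that add atoms: none
Why: SN2 quaternisation of triphenylphosphine by a primary benzylic bromide (Wittig salt formation); the salt should precipitate from toluene, which drives the reaction and purifies the product.

**Step 10**
Reactants: 15 {2-[formyl(1-(phenylsulfonyl)-6-prenylindol-3-yl)amino]-4-prenylbenzyl}triphenylphosphonium bromide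
Product: 17 1-(phenylsulfonyl)-6-prenyl-3-(6-prenylindol-1-yl)indole, via benzylic phosphorus ylide 16 (not isolated)
Conditions: KN(SiMe3)2 (1.05 equiv), THF–toluene (0.01 M), 0 °C → rt
Reagents that add atoms: none
Why: KN(SiMe3)2 removes a benzylic proton next to phosphorus, by far the most acidic C–H, to give ylide 16; its carbanionic carbon (future C3') adds to the formyl carbon on N1' (future C2'), and the oxaphosphetane collapses with loss of Ph3PO to the C2'=C3' bond, which is at once part of an aromatic pyrrole ring. The closest known reaction type is the intramolecular Wittig indole synthesis from (2-acylaminobenzyl)triphenylphosphonium salts, applied here to an N-aryl formamide. The one new ring (ylide carbon, C3a', C7a', N1', formyl carbon) closes in the 5-exo-trig mode, with the C=O bond outside the ring. No stereocentre is formed. The step needs attack at the formyl carbon rather than at sulfonyl sulfur, at a second molecule or by an external nucleophile, and three things should secure this: the ortho-substituted aryl ring stands roughly perpendicular to the formamide plane and holds the ylide carbon over the carbonyl π* orbital, the nitrogen lone pair is shared with two aromatic rings so the carbonyl is unusually electrophilic, and a non-nucleophilic silazide base at high dilution leaves no alkoxide that could strip the formyl or sulfonyl group.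

**Step 11**
Reactants: 17 1-(phenylsulfonyl)-6-prenyl-3-(6-prenylindol-1-yl)indole
Product: 18 6-prenyl-3-(6-prenylindol-1-yl)-1H-indole
Conditions: Mg turnings (10 equiv), MeOH–THF, rt, sonication
Reagents that add atoms: none
Why: Reductive N–S cleavage by single-electron transfer (Mg/MeOH desulfonylation of N-sulfonylindoles); isolated trisubstituted alkenes and the two indole rings are not reducible under these conditions.

**Compound list**

1 | 6-bromo-1H-indole | Brc1ccc2cc[nH]c2c1 | starting material
2 | tributyl(3-methylbut-2-en-1-yl)stannane | CCCC[Sn](CCCC)(CCCC)CC=C(C)C | starting material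
3 | 6-prenyl-1H-indole | CC(C)=CCc1ccc2cc[nH]c2c1 | intermediate
4 | 3-iodo-6-prenyl-1H-indole | CC(C)=CCc1ccc2c(I)c[nH]c2c1 | intermediate
5 | 3-iodo-1-(phenylsulfonyl)-6-prenylindole | CC(C)=CCc1ccc2c(I)cn(S(=O)(=O)c3ccccc3)c2c1 | intermediate
6 | (2-amino-4-bromophenyl)methanol | Nc1cc(Br)ccc1CO | starting material
7 | 5-bromo-2-[(tert-butyldimethylsilyloxy)methyl]aniline | Nc1cc(Br)ccc1CO[Si](C)(C)C(C)(C)C | intermediate
8 | 2-[(tert-butyldimethylsilyloxy)methyl]-5-prenylaniline | CC(C)=CCc1ccc(CO[Si](C)(C)C(C)(C)C)c(N)c1 | intermediate
9 | N-{2-[(tert-butyldimethylsilyloxy)methyl]-5-prenylphenyl}-1-(phenylsulfonyl)-6-prenylindol-3-amine | CC(C)=CCc1ccc(CO[Si](C)(C)C(C)(C)C)c(Nc2cn(S(=O)(=O)c3ccccc3)c3cc(CC=C(C)C)ccc23)c1 | intermediate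
10 | N-{2-[(tert-butyldimethylsilyloxy)methyl]-5-prenylphenyl}-N-[1-(phenylsulfonyl)-6-prenylindol-3-yl]formamide | O=CN(c1cn(S(=O)(=O)c2ccccc2)c2cc(CC=C(C)C)ccc12)c1cc(CC=C(C)C)ccc1CO[Si](C)(C)C(C)(C)C | intermediate
11 | N-[2-(hydroxymethyl)-5-prenylphenyl]-N-[1-(phenylsulfonyl)-6-prenylindol-3-yl]formamide | O=CN(c1cn(S(=O)(=O)c2ccccc2)c2cc(CC=C(C)C)ccc12)c1cc(CC=C(C)C)ccc1CO | intermediate
12 | 2-[formyl(1-(phenylsulfonyl)-6-prenylindol-3-yl)amino]-4-prenylbenzyl methanesulfonate | O=CN(c1cn(S(=O)(=O)c2ccccc2)c2cc(CC=C(C)C)ccc12)c1cc(CC=C(C)C)ccc1COS(C)(=O)=O | intermediate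
13 | N-[2-(bromomethyl)-5-prenylphenyl]-N-[1-(phenylsulfonyl)-6-prenylindol-3-yl]formamide | O=CN(c1cn(S(=O)(=O)c2ccccc2)c2cc(CC=C(C)C)ccc12)c1cc(CC=C(C)C)ccc1CBr | intermediate
14 | triphenylphosphine | c1ccc(P(c2ccccc2)c2ccccc2)cc1 | starting material
15 | {2-[formyl(1-(phenylsulfonyl)-6-prenylindol-3-yl)amino]-4-prenylbenzyl}triphenylphosphonium bromide | O=CN(c1cn(S(=O)(=O)c2ccccc2)c2cc(CC=C(C)C)ccc12)c1cc(CC=C(C)C)ccc1C[P+](c1ccccc1)(c1ccccc1)c1ccccc1.[Br-] | intermediate
16 | {2-[formyl(1-(phenylsulfonyl)-6-prenylindol-3-yl)amino]-4-prenylbenzylidene}triphenylphosphorane | O=CN(c1cn(S(=O)(=O)c2ccccc2)c2cc(CC=C(C)C)ccc12)c1cc(CC=C(C)C)ccc1C=P(c1ccccc1)(c1ccccc1)c1ccccc1 | intermediate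
17 | 1-(phenylsulfonyl)-6-prenyl-3-(6-prenylindol-1-yl)indole | CC(C)=CCc1ccc2c(-n3ccc4ccc(CC=C(C)C)cc43)cn(S(=O)(=O)c3ccccc3)c2c1 | intermediate
18 | 6-prenyl-3-(6-prenylindol-1-yl)-1H-indole | CC(C)=CCc1ccc2c(-n3ccc4ccc(CC=C(C)C)cc43)c[nH]c2c1 | target

**Step count**

- Total steps: 11.
- Longest linear sequence: 9 steps (1, 2, 5–11). The branch 3, 4, 5–11 is equally long.

**Steps most likely to fail**

**Step 10.**
- What may go wrong: the semi-stabilised ylide may add only slowly to the amide carbonyl. The tetrahedral adduct may also collapse by expelling the diarylamide nitrogen, which transfers the formyl group from N to C. Either course opens the way to loss of the formyl group or to intermolecular olefination.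
- Fallback: form the same C2'=C3' bond by reductive carbonyl coupling instead of olefination. It sets out from 11. MnO2 in CH2Cl2 at rt should oxidise the benzylic alcohol to N-(2-formyl-5-prenylphenyl)-N-[1-(phenylsulfonyl)-6-prenylindol-3-yl]formamide F1. Low-valent titanium (TiCl3, Zn, THF, reflux; oxo-amide McMurry-type coupling, the Fürstner indole synthesis) should then join the aldehyde and formamide carbons. The route is rejoined at 17.

**Step 7.**
- What may go wrong: unmasking a hydroxyl group six atoms from an activated N,N-diaryl formamide invites N→O formyl migration. In step 8 the same proximity could lead to O-alkylation of the formamide by the benzylic leaving group.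
- Fallback: install phosphorus before the formyl group, so that no hydroxyl or halide ever sits beside a formamide. It sets out from 9. Bu4NF in THF should give {2-[(1-(phenylsulfonyl)-6-prenylindol-3-yl)amino]-4-prenylphenyl}methanol F2. Ph3P·HBr in MeCN at 60 °C, the direct conversion of ortho-aminobenzylic alcohols into phosphonium salts, should give {2-[(1-(phenylsulfonyl)-6-prenylindol-3-yl)amino]-4-prenylbenzyl}triphenylphosphonium bromide F3; the phosphine keeps free HBr low. Acetic formic anhydride then formylates the nitrogen, and the route is rejoined at 15.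

**Step 5.**
- What may go wrong: C–N reductive elimination with the ortho-substituted aniline may be sluggish, the iodide may undergo protodeiodination, or carbonate may remove the sulfonyl group at 100 °C.
- Fallback: change both the nucleophile and the metal. It sets out from 8. Acetic formic anhydride should convert 8 into N-{2-[(tert-butyldimethylsilyloxy)methyl]-5-prenylphenyl}formamide F4. A Goldberg amidation of F4 with 5 (CuI, N,N'-dimethylethane-1,2-diamine, K3PO4, toluene, 110 °C) should then forge the C3–N bond with the formyl group already in place. The route is rejoined at 10 and step 6 is bypassed.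

**Further compounds**

F1 | step 10 | N-(2-formyl-5-prenylphenyl)-N-[1-(phenylsulfonyl)-6-prenylindol-3-yl]formamide | O=CN(c1cn(S(=O)(=O)c2ccccc2)c2cc(CC=C(C)C)ccc12)c1cc(CC=C(C)C)ccc1C=O
F2 | step 7 | {2-[(1-(phenylsulfonyl)-6-prenylindol-3-yl)amino]-4-prenylphenyl}methanol | CC(C)=CCc1ccc(CO)c(Nc2cn(S(=O)(=O)c3ccccc3)c3cc(CC=C(C)C)ccc23)c1
F3 | step 7 | {2-[(1-(phenylsulfonyl)-6-prenylindol-3-yl)amino]-4-prenylbenzyl}triphenylphosphonium bromide | CC(C)=CCc1ccc(C[P+](c2ccccc2)(c2ccccc2)c2ccccc2)c(Nc2cn(S(=O)(=O)c3ccccc3)c3cc(CC=C(C)C)ccc23)c1.[Br-]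
F4 | step 5 | N-{2-[(tert-butyldimethylsilyloxy)methyl]-5-prenylphenyl}formamide | O=CNc1cc(CC=C(C)C)ccc1CO[Si](C)(C)C(C)(C)C
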